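Assumption: the SMILES decodes as (3R,4S)-6-hydroxy-4-(4-hydroxy-3-methoxyphenyl)-3-(hydroxymethyl)-5-methoxy-3,4-dihydronaphthalene-2-carbaldehyde. I use aryl-dihydronaphthalene numbering: C1 = CH–Ar, C2 = CH–CH2OH, C3 = C–CHO, C4 = vinylic CH, C7–OH, C8–OMe. In that numbering the target is (1S,2R), with the C1 and C2 substituents trans. Reagents and catalysts are named in full but not numbered.

## Retrosynthetic overview

1. Target 9 comes from the (1S,2R)-2,3-dicarbaldehyde 8 by reducing only the non-conjugated C2–CHO.
2. Dialdehyde 8 comes from p-quinone methide 7 and succinaldehyde 6 in a one-pot catalytic asymmetric [4+2]. An enamine 1,6-addition forms C1–C2 and sets both stereocentres, then an enamine aldol condensation forms C3=C4.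
3. Quinone methide 7 comes from diarylmethyl acetate 4 by fluoride-triggered 1,6-elimination, which erases the racemic centre of 4.
4. Acetate 4 comes from two vanillin units. The C8a–C1 bond is made by directed lithiation at C2 of a vanillin acetal, which fixes the unusual 7-OH/8-OMe pattern that Friedel–Crafts or oxidative 8–8′ coupling routes do not deliver.
5. Both arenes are bought. Ring B is the only ring formed, and it is formed in the key step. All 20 carbons come from 2 × vanillin plus succinaldehyde.

## Route

**Step 1**
Reactants: 1, vanillin
Product: 2, 3-methoxy-4-(triisopropylsilyloxy)benzaldehyde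
Conditions: TIPSCl, imidazole, DMF, rt
Reagents that add atoms: triisopropylsilyl chloride, CC(C)[Si](Cl)(C(C)C)C(C)C
Why: Standard phenol silylation; TIPS survives n-BuLi, is a poor and bulky ortho-director (so C5 is not lithiated later), and is removed by fluoride.

**Step 2**
Reactants: 2
Product: 3, 3-methoxy-4-(triisopropylsilyloxy)benzaldehyde dimethyl acetal
Conditions: HC(OMe)3, p-TsOH·H2O (1 mol %), MeOH, rt; Et3N quench
Reagents that add atoms: trimethyl orthoformate, COC(OC)OC; methanol, CO
Why: Acid-catalysed acetalisation masks the aldehyde against BuLi and turns it into a directing group, and aryl TIPS ethers tolerate catalytic acid.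

**Step 3**
Reactants: 3 (nucleophile precursor) and 2 (electrophile)
Product: 4, (±)-[2-(dimethoxymethyl)-6-methoxy-5-(triisopropylsilyloxy)phenyl][3-methoxy-4-(triisopropylsilyloxy)phenyl]methyl acetate
Conditions: 3, n-BuLi (1.1 equiv), Et2O, 0 °C → rt; 2, THF, −78 → −20 °C; Ac2O, DMAP (cat.), → rt
Reagents that add atoms: acetic anhydride, CC(=O)OC(C)=O
Why: Directed ortho-metalation at the site flanked by OMe and acetal (cooperative 1,3-directing effect, as in 3,4-dialkoxybenzaldehyde acetals), then 1,2-addition to the aldehyde and in situ O-acetylation; the new centre is racemic but is destroyed in Step 5.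

**Step 4**
Reactants: 5, 2,5-dimethoxytetrahydrofuran
Product: 6, succinaldehyde (butanedial)
Conditions: H2O, 90 °C, 2 h; remove MeOH/H2O (toluene azeotrope), short-path distillation; use fresh
Reagents that add atoms: water, O
Why: Simple hydrolysis of the cyclic bis-acetal, and fresh distillation gives monomeric dialdehyde.

**Step 5**
Reactants: 4
Product: 7, 4-{[2-(dimethoxymethyl)-5-hydroxy-6-methoxyphenyl]methylidene}-2-methoxycyclohexa-2,5-dien-1-one (p-quinone methide; exocyclic E/Z irrelevant; not isolated)
Conditions: TBAF/AcOH (1:1, 2.2 equiv), THF–CH2Cl2, −20 → 0 °C; cold pH 7 buffer wash, Na2SO4; CH2Cl2 solution used at once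
Reagents that add atoms: none
Why: Fluoride-triggered desilylation followed by 1,6-elimination of acetate; only the pendant phenol is para to the leaving group (the ring-A phenol is meta), AcOH buffering keeps the phenols protonated to suppress oligomerisation, and partial early hydrolysis of the acetal to the aldehyde is harmless for Step 6.

**Step 6 (key step)**
Reactants: 7 and 6 (3 equiv)
Product: 8, (1S,2R)-7-hydroxy-1-(4-hydroxy-3-methoxyphenyl)-8-methoxy-1,2-dihydronaphthalene-2,3-dicarbaldehyde (1,2-trans)
Conditions: (R)-α,α-diphenylprolinol trimethylsilyl ether [C[Si](C)(C)OC(c1ccccc1)(c1ccccc1)[C@H]1CCCN1] (20 mol %), PhCO2H (20 mol %), CH2Cl2, −20 °C → rt, Ar; then H2O (10 equiv), AcOH (0.5 equiv), rt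
Reagents that add atoms: none (all atoms come from 7 and 6; 2 MeOH are lost, and the water that opens the acetal is expelled again in the condensation)
Why: Proposed new method: an enamine 1,6-addition/enamine aldol-condensation domino in which the one-face-shielded E-enamine of 6 attacks the exocyclic carbon of 7 irreversibly (driven by aromatisation) through a synclinal open transition state with the flat quinone-methide ring over the enamine nitrogen and the twisted di-ortho-substituted ring A pointing away; this gives the syn adduct, which becomes 1,2-trans on ring closure, and the (R)-catalyst gives C2 = R and hence C1 = S; the p-hydroxy-activated acetal then hydrolyses and the unbranched CH2CHO arm condenses through a second enamine with the ring-A aldehyde to close ring B, while the α-branched C2–CHO is too hindered to re-enaminate and trans is also the thermodynamic isomer; the closest known reaction types are aminocatalytic α-alkylation of aldehydes with p-quinone methides, diarylprolinol-ether Michael additions of succinaldehyde, and Michael/aldol-condensation organocascades.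

**Step 7**
Reactants: 8
Product: 9, vitedoin A, (1S,2R) = (3R,4S) in naphthaldehyde numbering
Conditions: NaBH4 (1.0 equiv), CH2Cl2–MeOH (1:1), −78 °C, TLC control; acetone, then aq NH4Cl
Reagents that add atoms: none
Why: Chemoselective borohydride reduction by kinetic discrimination: the isolated C2–CHO is far more electrophilic than the push–pull p-hydroxycinnamaldehyde-type C3–CHO, reduction at −78 °C is faster than C2 epimerisation so both centres are retained, and any over-reduced diol can be returned to 9 by MnO2 allylic oxidation.

## Compound list

1 | vanillin | COc1cc(C=O)ccc1O | starting material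
2 | 3-methoxy-4-(triisopropylsilyloxy)benzaldehyde | COc1cc(C=O)ccc1O[Si](C(C)C)(C(C)C)C(C)C | intermediate
3 | 3-methoxy-4-(triisopropylsilyloxy)benzaldehyde dimethyl acetal | COc1cc(C(OC)OC)ccc1O[Si](C(C)C)(C(C)C)C(C)C | intermediate
4 | (±)-[2-(dimethoxymethyl)-6-methoxy-5-(TIPSO)phenyl][3-methoxy-4-(TIPSO)phenyl]methyl acetate | CC(=O)OC(c1ccc(O[Si](C(C)C)(C(C)C)C(C)C)c(OC)c1)c1c(C(OC)OC)ccc(O[Si](C(C)C)(C(C)C)C(C)C)c1OC | intermediate
5 | 2,5-dimethoxytetrahydrofuran | COC1CCC(OC)O1 | starting material
6 | succinaldehyde | O=CCCC=O | intermediate
7 | 4-{[2-(dimethoxymethyl)-5-hydroxy-6-methoxyphenyl]methylidene}-2-methoxycyclohexa-2,5-dien-1-one | COC1=CC(=Cc2c(C(OC)OC)ccc(O)c2OC)C=CC1=O | intermediate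
8 | (1S,2R)-7-hydroxy-1-(4-hydroxy-3-methoxyphenyl)-8-methoxy-1,2-dihydronaphthalene-2,3-dicarbaldehyde | COc1cc([C@H]2c3c(ccc(O)c3OC)C=C(C=O)[C@@H]2C=O)ccc1O | intermediate
9 | vitedoin A | COc1cc([C@H]2c3c(ccc(O)c3OC)C=C(C=O)[C@@H]2CO)ccc1O | target

## Totals

Total steps: 7.
Longest linear sequence: 6 (1 → 2 → 3 → 4 → 7 → 8 → 9).

## Three steps most likely to fail

1. **Step 6.**
   - Risk: attack on the di-ortho-hindered quinone methide may be slow enough for succinaldehyde to self-aldolise.
   - Risk: imperfect facial selectivity at C1 would erode ee if the cis isomer epimerises at C2.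
   - Fallback: give up the domino and the dialdehyde, with these changes:
     - Use orthogonal silyl groups (pendant TBS, ring-A TIPS) so the ring-A acetal stays robust.
     - Use mono-masked 4,4-dimethoxybutanal as the enamine partner (DIBAL reduction of commercial 4,4-dimethoxybutanenitrile).
     - Reduce the adduct aldehyde in the same pot with NaBH4. This locks C2 as CH2OH and allows the C1 epimers to be separated.
     - Unmask both acetals with aqueous acid, close ring B in a separate amine-salt aldol condensation, and desilylate.
     - This sequence also removes Step 7.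

2. **Step 5.**
   - Risk: the free-phenol quinone methide may hydrate or oligomerise before use.
   - Fallback: never accumulate it. Intercept it with p-toluenesulfinic acid to give the bench-stable (4-hydroxyaryl)(aryl)methyl sulfone. Release the quinone methide slowly inside Step 6 under a biphasic NaHCO3 regime, so its stationary concentration stays low.

3. **Step 3.**
   - Risk: lithiation may occur at C6 or C5 instead of C2, or the hindered aryllithium may add poorly.
   - Fallback: reverse the polarity of the union, as follows:
     - Brominate commercial 3-hydroxy-2-methoxybenzaldehyde para to OH (C6) and silylate it.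
     - Add the aryllithium from TIPS-protected 4-bromo-2-methoxyphenol to its aldehyde; this carbon becomes C1.
     - Carry out Br/Li exchange on the alkoxide and quench with DMF to install C4.
     - After desilylation, the resulting 3-aryl-1-hydroxyphthalan (lactol) serves as the quinone methide precursor by Brønsted-acid dehydration in the key step.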